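The numbers are assumed; the rest is arithmetic.

Tank delta and flask eta look nearly the same: the same Q charge, and 20 s on average in delta against a run of 20 s in eta, but delta is continuous and backmixed while eta is closed. I want to know what separates their Q2.

the same everywhere: Q 2.0 mM

| flask | remark | time |
|---|---|---|
| delta | a single well-mixed tank run continuously and read at steady state, 20 s in it on average |  |
| theta | a single well-mixed tank run continuously and read at steady state, 200 s in it on average |  |
| eta | everything together in a closed stirred flask, run for 20 s | 20 s |

    Q2 → Z (k1 = 0.0283 s⁻¹)
    Q + Q2 → Q.Q2 (k2 = 11.8 M⁻¹ s⁻¹)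
    Q + Q ⇌ Q2 (K3 = 1490 M⁻¹, k3 = 14.7 M⁻¹ s⁻¹)

- in percentages every species weighs as the Q in it: one Q2 or Z counts as two
- in percentages every species weighs as the Q in it: one Q.Q2 counts as three
- a step written with two of one species runs at k times the square of its concentration and takes two of it each time
- the stated concentrations are those of everything mixed, before any reaction; amounts are the same in each set-up
- run time (eta): 20 s

- order of the set-ups by the amount of Q2 at the outlet or at the end, in percent of the Q put in, highest first (delta / theta / eta)
- amount of Q2 at the outlet or at the end, in percent of the Q put in, delta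
- amount of Q2 at the outlet or at the end, in percent of the Q put in, theta
- amount of Q2 at the outlet or at the end, in percent of the Q put in, eta

I compare rates at one moment. I call balance level (the quasi-steady-state level of Q2) the concentration of Q2 at which, for a given c_Q, Q2 is made net exactly as fast as it is used:

level = 14.7 M⁻¹ s⁻¹ × c_Q × c_Q / (0.0283 s⁻¹ + 11.8 M⁻¹ s⁻¹ × c_Q + 0.00987 s⁻¹)

As Q falls the level drifts down, and in eta Q2 peaks where it meets the level. Dimerisation alone halves Q in 17.0 s, so with a run longer than that I take eta near its peak and reckon at c_Q = 1.00 mM. This gives 29.4% of the charge, the balance level of eta at that c_Q.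

The tank adds washout to the denominator, 0.0500 s⁻¹, which is larger than 0.0283 s⁻¹. My trial for delta is c_Q = 1.20 mM:

level = 20.7%
Q fed net 0.0400 mM s⁻¹, Q consumed 0.0412 mM s⁻¹

The Q balance nearly closes, so I take 20.7% for delta, below my figure for eta. A rougher trial for theta, c_Q = 0.500 mM, gives 7.49%.

The forecast, from “a rough mental balance of the tanks and a coarse time-stepping of the flask”, says eta > delta > theta, with 20.4% for delta, 8.6% for theta and 28% for eta, figures that differ from mine.

The simulation gives eta > delta > theta: 20.4% in delta, 8.55% in theta, 29.7% in eta, against my 29.4% for eta. At 20.0 s eta holds Q at 46.8%, where the level is 26.2%, less than the 29.7% of Q2 present, and the making-to-using ratio there is 0.855. The neighbour of eta charged with 5.0 mM of Q ends with Q at 25.2%. Its level there is 17.7% of its charge, lower than the Q2 it holds, which is 32.3%.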